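**Retrosynthetic overview**
1. Target ⇒ C3 alcohol / C30 silyl ether / C11 carbinol; key disconnection C11–C12: carbonyl allylation of the cis-decalin C11 aldehyde 28 by the α-carbon of the 12-silyloxy-(2E,6E,10E)-farnesyl barium reagent (from chloride 34, made from farnesyl acetate). The surplus C11 oxygen is removed afterwards by Barton–McCombie reduction.
2. 28 ⇒ ring A ketone and gem-dimethyl from a Δ3 alkene (hydroboration, oxidation, methylation); 8α-OH from a hydroxyl-directed β-epoxide opened with inversion at C8; C11 from a [2,3]-Wittig–Still shift off a 7β-allylic alcohol (Wharton transposition of the enone epoxide).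
3. Ring order: ring B is (S)-carvone (C5 from the chiral pool); C10 is made quaternary by two α′-alkylations (butenyl, then methyl trans to isopropenyl); ring A is closed second by ring-closing metathesis, which fixes the cis ring fusion.

Assumption: the SMILES is taken literally, (5S,8R,9R,10S), i.e. H-5 cis to the C10 methyl (A/B cis-fused decalin); that diastereomer is the one made.

Convention: bicyclic compounds carry the target's decalin numbering (ring A: C1–C5, C10; ring B: C5–C10; C11 on C9; methyls on C4, C8, C10). β is the face of the C10 methyl; every bicycle has 5β-H and 10β-Me. ξ marks a centre carried as an epimer mixture that is removed later.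

**Route**

Step 1
Reactants: 1 (S)-(+)-carvone; 2 4-iodobut-1-ene
Product: 4 (5S,6RS)-6-(but-3-enyl)carvone, via lithium α′-dienolate 3 (not isolated)
Conditions: LiN(i-Pr)2, THF, −78 °C; then 2, DMPU, −78 → 0 °C
Reagents that add atoms: none
Why: Kinetic α′-deprotonation of the enone gives the cross-conjugated lithium dienolate, which is C-alkylated by the primary iodide (enolate alkylation); the new centre is an inconsequential mixture because it is re-enolised in step 2.

Step 2
Reactants: 4 (5S,6RS)-6-(but-3-enyl)carvone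
Product: 6 (5R,6S)-6-(but-3-enyl)-6-methylcarvone, via lithium enolate 5 (not isolated)
Conditions: LiN(i-Pr)2, THF, −78 °C; then MeI, −78 → 0 °C
Reagents that add atoms: iodomethane (CI)
Why: Enolate alkylation in which A(1,2) strain holds the neighbouring isopropenyl group pseudo-axial, so MeI enters on the opposite face and the quaternary carbon (future C10) is set with methyl trans and butenyl cis to isopropenyl.

Step 3
Reactants: 6 (5R,6S)-6-(but-3-enyl)-6-methylcarvone
Product: 7 cis-fused dienone (4,8,10-trimethyl-5β-H-decala-3,7-dien-9-one)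
Conditions: second-generation Grubbs catalyst (5 mol %), CH2Cl2 (0.01 M), 40 °C
Reagents that add atoms: none
Why: Ring-closing olefin metathesis of the cis-disposed butenyl and isopropenyl groups closes ring A as a trisubstituted cyclohexene and can only give the cis-fused decalin (H-5 and C10-Me on one face).

Step 4
Reactants: 7 cis-fused dienone
Product: 8 7β,8β-epoxy ketone
Conditions: 30% H2O2, NaOH (cat.), MeOH, 0 °C
Reagents that add atoms: hydrogen peroxide (OO)
Why: Weitz–Scheffer nucleophilic epoxidation touches only the enone, and hydroperoxide adds axially to C7 on the convex face anti to the C5–C4 bond (the carvone precedent), giving the 7β,8β-epoxide.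

Step 5
Reactants: 8 7β,8β-epoxy ketone
Product: 10 7β-allylic alcohol (Δ8), via epoxy hydrazone 9 (not isolated)
Conditions: N2H4·H2O, AcOH (cat.), MeOH, 0 °C → rt
Reagents that add atoms: none
Why: Wharton transposition (hydrazone formation, epoxide opening, loss of N2) gives the transposed allylic alcohol without touching the C7–O bond, so the carbinol stays 7β.

Step 6
Reactants: 10 7β-allylic alcohol
Product: 11 7β-(tributylstannyl)methyl ether
Conditions: KH, THF, 0 °C; then Bu3SnCH2I, rt
Reagents that add atoms: tributyl(iodomethyl)stannane (CCCC[Sn](CCCC)(CCCC)CI)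
Why: Williamson etherification of the potassium alkoxide with the iodomethylstannane installs the Wittig–Still precursor without affecting any stereocentre.

Step 7
Reactants: 11 7β-(tributylstannyl)methyl ether
Product: 13 9β-hydroxymethyl Δ3,Δ7-diene, via lithiomethyl ether 12 (not isolated)
Conditions: n-BuLi, THF, −78 → −20 °C; then H2O
Reagents that add atoms: none
Why: Tin–lithium exchange gives the α-alkoxymethyllithium, whose [2,3]-Wittig–Still rearrangement moves the CH2O unit suprafacially from the 7β-oxygen to C9, so C11 is β (cis to the C10 methyl, H-9 α) and the alkene shifts to C7=C8.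

Step 8
Reactants: 13 9β-hydroxymethyl Δ3,Δ7-diene
Product: 14 7β,8β-epoxy C11 alcohol
Conditions: VO(acac)2 (cat.), t-BuOOH, CH2Cl2, 0 °C → rt
Reagents that add atoms: tert-butyl hydroperoxide (CC(C)(C)OO)
Why: Hydroxyl-directed vanadium-catalysed epoxidation delivers oxygen to the alkene face syn to the homoallylic CH2OH (β) and leaves the undirected ring A alkene untouched.

Step 9
Reactants: 14 7β,8β-epoxy C11 alcohol
Product: 15 PMB ether of 14
Conditions: NaH, PMBCl, Bu4NI (cat.), THF/DMF, 0 °C → rt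
Reagents that add atoms: 4-methoxybenzyl chloride (COc1ccc(CCl)cc1)
Why: Williamson ether synthesis masks the primary alcohol for the acidic, radical, hydride and basic steps that follow; the alkoxide cannot reach the syn epoxide from the rear.

Step 10
Reactants: 15 PMB ether of 14
Product: 16 7β,8α-diol
Conditions: HClO4 (cat.), THF/H2O, 0 °C → rt
Reagents that add atoms: water (O)
Why: Acid-catalysed epoxide hydrolysis in which water opens the protonated trisubstituted epoxide at the tertiary carbon C8 with inversion (borderline SN1/SN2, trans-diaxial), giving 8α-OH/8β-Me and leaving the 7β-hydroxyl.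

Step 11
Reactants: 16 7β,8α-diol
Product: 17 7-O-phenoxythiocarbonyl derivative
Conditions: PhOC(S)Cl, pyridine, DMAP (cat.), CH2Cl2, rt
Reagents that add atoms: O-phenyl chlorothionoformate (S=C(Cl)Oc1ccccc1)
Why: Chemoselective thioacylation of the secondary 7-hydroxyl (the tertiary 8-hydroxyl does not react) gives the Barton–McCombie substrate.

Step 12
Reactants: 17 7-O-phenoxythiocarbonyl derivative
Product: 18 8α-tertiary alcohol (C7 deoxygenated)
Conditions: Bu3SnH, AIBN (cat.), toluene, 100 °C
Reagents that add atoms: none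
Why: Barton–McCombie radical deoxygenation removes the C7 oxygen; the C8 stereocentre and the alkene are not involved.

Step 13
Reactants: 18 8α-tertiary alcohol
Product: 19 8α-triethylsilyl ether
Conditions: TESOTf, 2,6-lutidine, CH2Cl2, 0 °C
Reagents that add atoms: triethylsilyl trifluoromethanesulfonate (CC[Si](CC)(CC)OS(=O)(=O)C(F)(F)F)
Why: Silylation with the silyl triflate masks the tertiary alcohol against O-methylation in step 16 and against retro-aldol or elimination at the later β-oxy aldehyde stage.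

Step 14
Reactants: 19 8α-triethylsilyl ether
Product: 21 C3 alcohol (3ξ,4ξ), via C3 alkylborane 20 (not isolated)
Conditions: BH3·THF, THF, 0 °C → rt; then NaOH, H2O2
Reagents that add atoms: hydrogen peroxide (OO)
Why: Hydroboration–oxidation places boron and then hydroxyl on the less substituted C3 of the ring A alkene (anti-Markovnikov); the C3/C4 configurations do not matter because both centres are planarised in steps 15 and 16.

Step 15
Reactants: 21 C3 alcohol
Product: 22 4-methyl-3-ketone (4ξ)
Conditions: DMP, CH2Cl2, rt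
Reagents that add atoms: none
Why: Dess–Martin oxidation converts the secondary alcohol into the ketone without touching the silyl or PMB ethers.

Step 16
Reactants: 22 4-methyl-3-ketone
Product: 24 4,4-dimethyl-3-ketone, via potassium Δ3-enolate 23 (not isolated)
Conditions: KOt-Bu, t-BuOH/THF, rt; then MeI
Reagents that add atoms: iodomethane (CI)
Why: Thermodynamic enolisation toward the more substituted C4 (also the preferred direction in a cis-fused 3-decalone) followed by C-methylation (enolate alkylation) installs the gem-dimethyl group.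

Step 17
Reactants: 24 4,4-dimethyl-3-ketone
Product: 25 C3 alcohol (3ξ)
Conditions: NaBH4, MeOH/THF, 0 °C
Reagents that add atoms: none
Why: Borohydride reduction turns the ketone into an alcohol that can be carried past the organobarium step; its configuration is immaterial since it is re-oxidised in step 30.

Step 18
Reactants: 25 C3 alcohol
Product: 26 C3 TBS ether
Conditions: TBSOTf, 2,6-lutidine, CH2Cl2, 0 °C → rt
Reagents that add atoms: tert-butyldimethylsilyl trifluoromethanesulfonate (CC(C)(C)[Si](C)(C)OS(=O)(=O)C(F)(F)F)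
Why: Silyl ether formation with the reactive triflate protects the hindered neopentyl-type alcohol.

Step 19
Reactants: 26 C3 TBS ether
Product: 27 C11 primary alcohol
Conditions: DDQ, CH2Cl2/H2O, 0 °C → rt
Reagents that add atoms: none
Why: Oxidative PMB cleavage (benzylic hydride abstraction by DDQ, then hydrolysis) frees the C11 alcohol and leaves both silyl ethers in place.

Step 20
Reactants: 27 C11 primary alcohol
Product: 28 C11 aldehyde
Conditions: DMP, pyridine, CH2Cl2, 0 °C
Reagents that add atoms: none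
Why: Buffered Dess–Martin oxidation gives the aldehyde without epimerising C9 or eliminating the β-silyloxy group.

Step 21
Reactants: 29 (2E,6E)-farnesyl acetate
Product: 30 (2E,6E,10E)-12-hydroxyfarnesyl acetate
Conditions: SeO2 (cat.), t-BuOOH, salicylic acid (cat.), CH2Cl2, rt
Reagents that add atoms: tert-butyl hydroperoxide (CC(C)(C)OO)
Why: Riley allylic oxidation (ene reaction, then [2,3] shift) is selective for the (E)-methyl of the terminal trisubstituted alkene and gives the (10E)-allylic alcohol.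

Step 22
Reactants: 30 (2E,6E,10E)-12-hydroxyfarnesyl acetate
Product: 31 12-TBS ether acetate
Conditions: TBSCl, imidazole, DMF, rt
Reagents that add atoms: tert-butyldimethylsilyl chloride (CC(C)(C)[Si](C)(C)Cl)
Why: Standard silylation protects the future C30 oxygen with a group that tolerates the organobarium reagent.

Step 23
Reactants: 31 12-TBS ether acetate
Product: 32 12-silyloxyfarnesol
Conditions: K2CO3 (cat.), MeOH, rt
Reagents that add atoms: none
Why: Base-catalysed transesterification (methanolysis) removes the acetate and leaves the silyl ether and the alkene geometries intact.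

Step 24
Reactants: 32 12-silyloxyfarnesol
Product: 34 12-silyloxyfarnesyl chloride, via allylic mesylate 33 (not isolated)
Conditions: MsCl, Et3N, CH2Cl2, −40 °C; then LiCl, THF, 0 °C
Reagents that add atoms: lithium chloride ([Li+].[Cl-])
Why: Mesylation and SN2 displacement by chloride give the primary allylic chloride without allylic transposition, so the 2E geometry is kept.

Step 25
Reactants: 28 C11 aldehyde; 34 12-silyloxyfarnesyl chloride
Product: 36 C11 homoallylic alcohol (11ξ), via allylbarium chloride 35 (not isolated)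
Conditions: BaI2, Li(C12H10) (lithium biphenylide), THF, rt (gives zerovalent barium); then 34, −78 °C; then 28, −78 °C; aq. NH4Cl
Reagents that add atoms: none
Why: Carbonyl allylation in which the allylic barium reagent adds to the aldehyde through its primary α-carbon with retention of the 2E geometry, forming the C11–C12 bond that joins the two fragments; the carbinol configuration is irrelevant.

Step 26
Reactants: 36 C11 homoallylic alcohol
Product: 37 C11 imidazolylthiocarbonyl derivative
Conditions: Im2C=S, DMAP (cat.), toluene, 80 °C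
Reagents that add atoms: 1,1'-thiocarbonyldiimidazole (S=C(n1ccnc1)n1ccnc1)
Why: Thioacylation under non-basic conditions (no silyl migration from the C8 oxygen) prepares the hindered secondary carbinol for Barton–McCombie reduction.

Step 27
Reactants: 37 C11 imidazolylthiocarbonyl derivative
Product: 38 tris-silyl ether of the C3,C8,C30-triol
Conditions: Bu3SnH, AIBN (cat.), toluene, 100 °C
Reagents that add atoms: none
Why: Barton–McCombie radical deoxygenation removes the C11 oxygen; at this tin hydride concentration the homoallylic radical is reduced before it can cyclise, so the C13 alkene stays E.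

Step 28
Reactants: 38 tris-silyl ether
Product: 39 C3,C8,C30-triol
Conditions: Bu4NF, THF, 50 °C
Reagents that add atoms: none
Why: Fluoride-mediated desilylation removes the two TBS ethers and the tertiary TES ether in one operation.

Step 29
Reactants: 39 C3,C8,C30-triol
Product: 40 C30 monoacetate
Conditions: Ac2O (1.1 equiv), pyridine, CH2Cl2, 0 °C
Reagents that add atoms: acetic anhydride (CC(=O)OC(C)=O)
Why: Acylation is selective for the unhindered primary allylic alcohol over the neopentyl-type C3 alcohol and the tertiary C8 alcohol.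

Step 30
Reactants: 40 C30 monoacetate
Product: 41 target
Conditions: DMP, CH2Cl2, rt
Reagents that add atoms: none
Why: Dess–Martin oxidation converts the C3 alcohol into the ketone, the tertiary alcohol, allylic acetate and alkenes being inert, and none of the four stereocentres is touched.

**Compound list**
1 | (S)-(+)-carvone, (5S)-2-methyl-5-(prop-1-en-2-yl)cyclohex-2-en-1-one | CC1=CC[C@@H](CC1=O)C(C)=C | starting material
2 | 4-iodobut-1-ene | C=CCCI | starting material
3 | lithium α′-dienolate of 1 | CC1=CC[C@@H](C=C1O[Li])C(C)=C | intermediate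
4 | (5S,6RS)-6-(but-3-en-1-yl)-2-methyl-5-(prop-1-en-2-yl)cyclohex-2-en-1-one | CC1=CC[C@H](C(C)=C)C(CCC=C)C1=O | intermediate
5 | lithium enolate of 4 | CC1=CC[C@H](C(C)=C)C(CCC=C)=C1O[Li] | intermediate
6 | (5R,6S)-6-(but-3-en-1-yl)-2,6-dimethyl-5-(prop-1-en-2-yl)cyclohex-2-en-1-one (methyl trans to isopropenyl) | CC1=CC[C@H](C(C)=C)[C@](C)(CCC=C)C1=O | intermediate
7 | (4aR,8aS)-2,5,8a-trimethyl-4a,7,8,8a-tetrahydronaphthalen-1(4H)-one; 4,8,10-trimethyl-5β-H-decala-3,7-dien-9-one | CC1=CC[C@@H]2C(C)=CCC[C@]2(C)C1=O | intermediate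
8 | 7β,8β-epoxy-4,8,10-trimethyl-5β-H-decal-3-en-9-one | C[C@]12O[C@H]1C[C@@H]3C(C)=CCC[C@]3(C)C2=O | intermediate
9 | hydrazone of 8 | C[C@]12O[C@H]1C[C@@H]3C(C)=CCC[C@]3(C)C2=NN | intermediate
10 | 4,8,10-trimethyl-5β-H-decala-3,8-dien-7β-ol | CC1=C[C@@]2(C)CCC=C(C)[C@H]2C[C@@H]1O | intermediate
11 | 7β-[(tributylstannyl)methoxy]-4,8,10-trimethyl-5β-H-decala-3,8-diene | CC1=C[C@@]2(C)CCC=C(C)[C@H]2C[C@@H]1OC[Sn](CCCC)(CCCC)CCCC | intermediate
12 | 7β-(lithiomethoxy)-4,8,10-trimethyl-5β-H-decala-3,8-diene | CC1=C[C@@]2(C)CCC=C(C)[C@H]2C[C@@H]1OC[Li] | intermediate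
13 | (4,8,10-trimethyl-5β-H-decala-3,7-dien-9β-yl)methanol (9α-H) | OC[C@H]1C(C)=CC[C@@H]2C(C)=CCC[C@]12C | intermediate
14 | (7β,8β-epoxy-4,8,10-trimethyl-5β-H-decal-3-en-9β-yl)methanol | OC[C@H]1[C@@]2(C)O[C@H]2C[C@@H]3C(C)=CCC[C@]13C | intermediate
15 | 11-O-(4-methoxybenzyl) ether of 14 | COc1ccc(COC[C@H]2[C@@]3(C)O[C@H]3C[C@@H]4C(C)=CCC[C@]24C)cc1 | intermediate
16 | 9β-[(4-methoxybenzyloxy)methyl]-4,8β,10β-trimethyl-5β-H-decal-3-ene-7β,8α-diol | COc1ccc(COC[C@H]2[C@](C)(O)[C@@H](O)C[C@@H]3C(C)=CCC[C@]23C)cc1 | intermediate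
17 | 7-O-(phenoxythiocarbonyl) derivative of 16 | COc1ccc(COC[C@H]2[C@](C)(O)[C@@H](OC(=S)Oc3ccccc3)C[C@@H]4C(C)=CCC[C@]24C)cc1 | intermediate
18 | 9β-[(4-methoxybenzyloxy)methyl]-4,8β,10β-trimethyl-5β-H-decal-3-en-8α-ol | COc1ccc(COC[C@H]2[C@](C)(O)CC[C@@H]3C(C)=CCC[C@]23C)cc1 | intermediate
19 | 8α-O-triethylsilyl ether of 18 | COc1ccc(COC[C@H]2[C@](C)(O[Si](CC)(CC)CC)CC[C@@H]3C(C)=CCC[C@]23C)cc1 | intermediate
20 | C3 alkylborane from 19 (3ξ,4ξ) | COc1ccc(COC[C@H]2[C@](C)(O[Si](CC)(CC)CC)CC[C@@H]3C(C)C(B)CC[C@]23C)cc1 | intermediate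
21 | 3ξ-hydroxy-4ξ-methyl compound (saturated ring A) | COc1ccc(COC[C@H]2[C@](C)(O[Si](CC)(CC)CC)CC[C@@H]3C(C)C(O)CC[C@]23C)cc1 | intermediate
22 | 3-oxo-4ξ-methyl compound | COc1ccc(COC[C@H]2[C@](C)(O[Si](CC)(CC)CC)CC[C@@H]3C(C)C(=O)CC[C@]23C)cc1 | intermediate
23 | potassium Δ3-enolate of 22 | COc1ccc(COC[C@H]2[C@](C)(O[Si](CC)(CC)CC)CC[C@@H]3C(C)=C(O[K])CC[C@]23C)cc1 | intermediate
24 | 9β-[(4-methoxybenzyloxy)methyl]-4,4,8β,10β-tetramethyl-8α-(triethylsilyloxy)-5β-H-decalin-3-one | COc1ccc(COC[C@H]2[C@](C)(O[Si](CC)(CC)CC)CC[C@@H]3C(C)(C)C(=O)CC[C@]23C)cc1 | intermediate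
25 | 3ξ-alcohol from 24 | COc1ccc(COC[C@H]2[C@](C)(O[Si](CC)(CC)CC)CC[C@@H]3C(C)(C)C(O)CC[C@]23C)cc1 | intermediate
26 | 3ξ-O-TBS ether of 25 | COc1ccc(COC[C@H]2[C@](C)(O[Si](CC)(CC)CC)CC[C@@H]3C(C)(C)C(O[Si](C)(C)C(C)(C)C)CC[C@]23C)cc1 | intermediate
27 | [3ξ-(TBS-oxy)-8α-(TES-oxy)-4,4,8β,10β-tetramethyl-5β-H-decalin-9β-yl]methanol | OC[C@H]1[C@](C)(O[Si](CC)(CC)CC)CC[C@@H]2C(C)(C)C(O[Si](C)(C)C(C)(C)C)CC[C@]12C | intermediate
28 | 3ξ-(TBS-oxy)-8α-(TES-oxy)-4,4,8β,10β-tetramethyl-5β-H-decalin-9β-carbaldehyde | O=C[C@H]1[C@](C)(O[Si](CC)(CC)CC)CC[C@@H]2C(C)(C)C(O[Si](C)(C)C(C)(C)C)CC[C@]12C | intermediate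
29 | (2E,6E)-farnesyl acetate | CC(C)=CCC/C(C)=C/CC/C(C)=C/COC(C)=O | starting material
30 | (2E,6E,10E)-12-hydroxy-3,7,11-trimethyldodeca-2,6,10-trien-1-yl acetate | OC/C(C)=C/CC/C(C)=C/CC/C(C)=C/COC(C)=O | intermediate
31 | (2E,6E,10E)-12-(TBS-oxy)-3,7,11-trimethyldodeca-2,6,10-trien-1-yl acetate | CC(C)(C)[Si](C)(C)OC/C(C)=C/CC/C(C)=C/CC/C(C)=C/COC(C)=O | intermediate
32 | (2E,6E,10E)-12-(TBS-oxy)-3,7,11-trimethyldodeca-2,6,10-trien-1-ol | CC(C)(C)[Si](C)(C)OC/C(C)=C/CC/C(C)=C/CC/C(C)=C/CO | intermediate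
33 | methanesulfonate of 32 | CC(C)(C)[Si](C)(C)OC/C(C)=C/CC/C(C)=C/CC/C(C)=C/COS(C)(=O)=O | intermediate
34 | (2E,6E,10E)-12-(TBS-oxy)-3,7,11-trimethyldodeca-2,6,10-trien-1-yl chloride | CC(C)(C)[Si](C)(C)OC/C(C)=C/CC/C(C)=C/CC/C(C)=C/CCl | intermediate
35 | allylbarium chloride from 34 | CC(C)(C)[Si](C)(C)OC/C(C)=C/CC/C(C)=C/CC/C(C)=C/C[Ba]Cl | intermediate
36 | 11ξ-hydroxy coupled product (tris-silyl ether, 13E,17E,21E) | CC(C)(C)[Si](C)(C)OC/C(C)=C/CC/C(C)=C/CC/C(C)=C/CC(O)[C@H]1[C@](C)(O[Si](CC)(CC)CC)CC[C@@H]2C(C)(C)C(O[Si](C)(C)C(C)(C)C)CC[C@]12C | intermediate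
37 | 11-O-(imidazol-1-ylthiocarbonyl) derivative of 36 | CC(C)(C)[Si](C)(C)OC/C(C)=C/CC/C(C)=C/CC/C(C)=C/CC(OC(=S)n1ccnc1)[C@H]1[C@](C)(O[Si](CC)(CC)CC)CC[C@@H]2C(C)(C)C(O[Si](C)(C)C(C)(C)C)CC[C@]12C | intermediate
38 | 3ξ,30-bis-O-TBS, 8α-O-TES ether of the 5-epi-polypoda-13E,17E,21E-triene-3,8,30-triol | CC(C)(C)[Si](C)(C)OC/C(C)=C/CC/C(C)=C/CC/C(C)=C/CC[C@H]1[C@](C)(O[Si](CC)(CC)CC)CC[C@@H]2C(C)(C)C(O[Si](C)(C)C(C)(C)C)CC[C@]12C | intermediate
39 | free 3ξ,8α,30-triol | OC/C(C)=C/CC/C(C)=C/CC/C(C)=C/CC[C@H]1[C@](C)(O)CC[C@@H]2C(C)(C)C(O)CC[C@]12C | intermediate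
40 | 30-O-acetyl-3ξ,8α-diol | CC(=O)OC/C(C)=C/CC/C(C)=C/CC/C(C)=C/CC[C@H]1[C@](C)(O)CC[C@@H]2C(C)(C)C(O)CC[C@]12C | intermediate
41 | target as drawn, (5S,8R,9R,10S) | CC(=O)OC/C(C)=C/CC/C(C)=C/CC/C(C)=C/CC[C@@H]1[C@@]2(C)CCC(=O)C(C)(C)[C@H]2CC[C@@]1(C)O | target

**Totals and risks**
Total step count: 30. Longest linear sequence: 26 steps (steps 1–20 and 25–30, from carvone); the side-chain branch is steps 21–24.

Most likely to fail, step 5 (Wharton transposition at a ketone flanked by two fully substituted carbons, where hydrazone formation may be too slow): set out from 8 and reduce it (NaBH4, CeCl3, MeOH) to the epoxy alcohol F1. Convert F1 (NaH, CS2, MeI) into the S-methyl xanthate F2. Bu3SnH/AIBN then gives the C9 radical, which opens the adjacent epoxide; hydrogen transfer to the resulting 7β-alkoxy radical (Barton-type radical fragmentation instead of a hydrazone route) returns to the route at 10.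

Most likely to fail, step 7 ([2,3]-Wittig–Still shift to a carbon next to the quaternary C10, with [1,2]-shift or simple protonation as competitors): set out from 10 and heat it with Me2NCH(OMe)2 in xylene at 140 °C. The Büchi [2,3]-sigmatropic rearrangement of the derived alkoxy(amino)carbene, again suprafacial, gives the N,N-dimethyl 9β-carboxamide F3. LiBHEt3 reduces the amide to the primary alcohol and the route is rejoined at 13.

Most likely to fail, step 25 (α-selective allylbarium addition to a very hindered, enolisable aldehyde): set out from 27 and 34 and couple by sulfone alkylation instead. Convert 27 (Tf2O, 2,6-lutidine, −78 °C) into the C11 triflate F4. Convert 34 (PhSO2Na, DMF) into the allylic phenyl sulfone F5. Deprotonate F5 (n-BuLi, THF/HMPA, −78 °C) and alkylate with F4 to give the C12-sulfonyl coupled product F6. Reductive desulfonylation with PdCl2(dppp) (cat.) and LiBHEt3 rejoins the route at 38, which also saves steps 26 and 27.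

**Further compounds**
F1 | step 5 | 7β,8β-epoxy-4,8,10-trimethyl-5β-H-decal-3-en-9ξ-ol | C[C@]12O[C@H]1C[C@@H]3C(C)=CCC[C@]3(C)C2O
F2 | step 5 | O-(7β,8β-epoxy-4,8,10-trimethyl-5β-H-decal-3-en-9ξ-yl) S-methyl dithiocarbonate | C[C@]12O[C@H]1C[C@@H]3C(C)=CCC[C@]3(C)C2OC(=S)SC
F3 | step 7 | N,N-dimethyl-4,8,10-trimethyl-5β-H-decala-3,7-diene-9β-carboxamide | CN(C)C(=O)[C@H]1C(C)=CC[C@@H]2C(C)=CCC[C@]12C
F4 | step 25 | trifluoromethanesulfonate of 27 | O=S(=O)(OC[C@H]1[C@](C)(O[Si](CC)(CC)CC)CC[C@@H]2C(C)(C)C(O[Si](C)(C)C(C)(C)C)CC[C@]12C)C(F)(F)F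
F5 | step 25 | (2E,6E,10E)-12-(TBS-oxy)-3,7,11-trimethyldodeca-2,6,10-trien-1-yl phenyl sulfone | CC(C)(C)[Si](C)(C)OC/C(C)=C/CC/C(C)=C/CC/C(C)=C/CS(=O)(=O)c1ccccc1
F6 | step 25 | 12ξ-phenylsulfonyl derivative of 38 | CC(C)(C)[Si](C)(C)OC/C(C)=C/CC/C(C)=C/CC/C(C)=C/C(C[C@H]1[C@](C)(O[Si](CC)(CC)CC)CC[C@@H]2C(C)(C)C(O[Si](C)(C)C(C)(C)C)CC[C@]12C)S(=O)(=O)c1ccccc1
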